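**Plan**

1. Cuts, from late to early: the propanoate C–O bond; the C4 methyl, traced back to a carbonyl carbon; ring A at C4–C5 with re-formation of a C1–O bond (retro Ireland–Claisen); C1–C10 (carbonylative Negishi coupling); C12–C13 (B-alkyl Suzuki–Miyaura coupling); C9–C11 (enolate Michael addition); C8–CH3 (conjugate addition).
2. Enabling feature: in ring A the carbon substituent on C4, C4, C5 and the C1=C10 alkene form a γ,δ-unsaturated carboxyl array whose ends C1 and C4 are already bridged by C2–C3. The Claisen precursor is therefore a six-membered lactone (temporary ring) that carries the ring-B cyclohexenyl group on its carbinol carbon C1.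
3. The boat transition state places the lactone carbon cis to C6. That carbon is therefore taken down to the C4 methyl afterwards, and an ester added to C4 beforehand (helper) becomes the C4 carboxyl.
4. Forward order: ring B is present from the start (2-methylcyclohexenone); C8 and C9 are set, the side chain is coupled on, the enol triflate is acylated, the lactone is formed, and ring A is closed last by ring contraction; then CO2H→CHO→CH3, deprotection and propanoylation.
5. Stereochemistry: C8 from ligand-controlled conjugate addition; C9 from enolate attack anti to the C8 methyl; C1 (temporary) from Corey–Bakshi–Shibata reduction; C5 and C4 from chirality transfer through the boat; the E-alkene from syn-hydrozirconation and stereoretentive coupling.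

Key step: step 11

Remark: locants C1–C15 are the halimane locants of the target (ring A = C1–C5 and C10; ring B = C5–C10; chain C11–C15 on C9); the antipode of the phosphoramidite ligand in step 1 is assumed to be the one giving the 3R centre; SC = (E)-5-(tert-butyldiphenylsilyloxy)-3-methylpent-3-en-1-yl, TMSE = 2-(trimethylsilyl)ethyl.

**Route**

Step 1
Reactants: 1 2-methylcyclohex-2-en-1-one
Product: 3 (R)-[(2,3-dimethylcyclohex-1-en-1-yl)oxy]trimethylsilane, via dimethylaluminium enolate 2 (not isolated)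
Conditions: Me3Al, Cu(O2C-2-thienyl) (cat.), BINOL-derived phosphoramidite ligand (cat.), Et2O, −30 °C; then Me3SiOTf, THF, 0 °C
Reagents that add atoms: trimethylaluminium C[Al](C)C; trimethylsilyl trifluoromethanesulfonate C[Si](C)(C)OS(=O)(=O)C(F)(F)F
Why: Copper-catalysed asymmetric conjugate addition of the methyl group to the 2-substituted enone should set C8 (R) under ligand control, and O-silylation of the aluminium enolate fixes the enolate regiochemistry (C9=C10) for step 2.

Step 2
Reactants: 3 (R)-[(2,3-dimethylcyclohex-1-en-1-yl)oxy]trimethylsilane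
Product: 5 (2S,3R)-2,3-dimethyl-2-[2-(phenylsulfinyl)ethyl]cyclohexan-1-one (both sulfur epimers), via lithium enolate 4 (not isolated)
Conditions: MeLi, THF, 0 °C to rt; then phenyl vinyl sulfoxide, −78 to −20 °C
Reagents that add atoms: phenyl vinyl sulfoxide C=CS(=O)c1ccccc1
Why: Methyllithium cleaves the silyl enol ether to the regiodefined lithium enolate, whose Michael addition to the vinyl sulfoxide (a vinyl cation equivalent) should occur anti to the pseudoaxial C8 methyl, creating quaternary C9 with the two methyls cis.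

Step 3
Reactants: 5 (2S,3R)-2,3-dimethyl-2-[2-(phenylsulfinyl)ethyl]cyclohexan-1-one
Product: 6 (2S,3R)-2-ethenyl-2,3-dimethylcyclohexan-1-one
Conditions: xylene, CaCO3, 135 °C
Reagents that add atoms: none
Why: Thermal syn-elimination of the sulfoxide (sulfoxide pyrolysis) should unmask the vinyl group, and since C9 carries no hydrogen only the terminal alkene can form.

Step 4
Reactants: 7 but-2-yn-1-ol
Product: 8 (but-2-yn-1-yloxy)(tert-butyl)diphenylsilane
Conditions: t-BuPh2SiCl, imidazole, CH2Cl2, rt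
Reagents that add atoms: tert-butyl(chloro)diphenylsilane CC(C)(C)[Si](Cl)(c1ccccc1)c1ccccc1
Why: Standard silyl ether formation gives a protecting group that should survive strong bases, palladium catalysis, heat and mild acid.

Step 5
Reactants: 8 (but-2-yn-1-yloxy)(tert-butyl)diphenylsilane
Product: 10 (E)-tert-butyl[(3-iodobut-2-en-1-yl)oxy]diphenylsilane, via alkenylzirconocene chloride 9 (not isolated)
Conditions: Cp2Zr(H)Cl (excess), THF, rt to 40 °C; then I2, 0 °C
Reagents that add atoms: iodine II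
Why: syn-Hydrozirconation should place zirconium on the alkyne carbon next to the methyl group (the less hindered position after equilibration), and iodination with retention gives the (E)-vinyl iodide that fixes the C13=C14 geometry.

Step 6
Reactants: 6 (2S,3R)-2-ethenyl-2,3-dimethylcyclohexan-1-one; 10 (E)-tert-butyl[(3-iodobut-2-en-1-yl)oxy]diphenylsilane
Product: 12 (2S,3R)-2-SC-2,3-dimethylcyclohexan-1-one, via alkyl-9-BBN borane 11 (not isolated)
Conditions: 9-BBN, THF, 0 °C to rt; then 10, PdCl2(dppf) (cat.), AsPh3, Cs2CO3, DMF/H2O, rt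
Reagents that add atoms: none
Why: Anti-Markovnikov hydroboration of the terminal vinyl group and B-alkyl Suzuki–Miyaura coupling with retention of alkene geometry join C12 to C13 and complete the side chain, the α-quaternary ketone being expected to react with 9-BBN more slowly than the terminal alkene.

Step 7
Reactants: 12 (2S,3R)-2-SC-2,3-dimethylcyclohexan-1-one
Product: 14 (5R,6S)-6-SC-5,6-dimethylcyclohex-1-en-1-yl trifluoromethanesulfonate, via potassium enolate 13 (not isolated)
Conditions: KN(SiMe3)2, THF, −78 °C; then PhNTf2, −78 to 0 °C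
Reagents that add atoms: N-phenylbis(trifluoromethanesulfonimide) O=S(=O)(N(c1ccccc1)S(=O)(=O)C(F)(F)F)C(F)(F)F
Why: Because C9 is quaternary the ketone can enolise only toward C5, so deprotonation and O-triflation should give the single enol triflate with the C10=C5 double bond.

Step 8
Reactants: 14 (5R,6S)-6-SC-5,6-dimethylcyclohex-1-en-1-yl trifluoromethanesulfonate; 15 (4-ethoxy-4-oxobutyl)zinc bromide
Product: 16 ethyl 5-[(5R,6S)-6-SC-5,6-dimethylcyclohex-1-en-1-yl]-5-oxopentanoate
Conditions: Pd(PPh3)4 (cat.), LiCl, CO (1 atm), THF/NMP, 50 °C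
Reagents that add atoms: carbon monoxide [C-]#[O+]
Why: Oxidative addition of zerovalent palladium to the enol triflate, CO insertion and transmetalation from the alkylzinc (carbonylative Negishi coupling) form the C10–C1 bond as an enone, CO insertion being expected to outrun direct alkyl transfer at this hindered alkenylpalladium centre.

Step 9
Reactants: 16 ethyl 5-[(5R,6S)-6-SC-5,6-dimethylcyclohex-1-en-1-yl]-5-oxopentanoate
Product: 18 (6S)-6-[(5R,6S)-6-SC-5,6-dimethylcyclohex-1-en-1-yl]oxan-2-one, via hydroxy ester 17 (not isolated)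
Conditions: (R)-Me-CBS oxazaborolidine (cat.), catecholborane, toluene, −78 °C; then PPTS (cat.), toluene, 50 °C
Reagents that add atoms: none
Why: Corey–Bakshi–Shibata reduction with the branched alkenyl group as the large substituent should set the (S)-carbinol C1 under reagent control, and acid-catalysed transesterification then closes the δ-lactone.

Step 10
Reactants: 18 (6S)-6-[(5R,6S)-6-SC-5,6-dimethylcyclohex-1-en-1-yl]oxan-2-one
Product: 20 TMSE (6S)-2-oxo-6-[(5R,6S)-6-SC-5,6-dimethylcyclohex-1-en-1-yl]oxane-3-carboxylate (C3 epimers), via lithium enolate 19 (not isolated)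
Conditions: LiN(SiMe3)2 (2.2 equiv), THF, −78 °C; then 4-nitrophenyl 2-(trimethylsilyl)ethyl carbonate, −78 to −30 °C
Reagents that add atoms: 4-nitrophenyl 2-(trimethylsilyl)ethyl carbonate C[Si](C)(C)CCOC(=O)Oc1ccc(cc1)[N+](=O)[O-]
Why: C-acylation of the lactone enolate by the activated carbonate (enolate alkoxycarbonylation, excess base because the product is more acidic) installs the ester that becomes the C4 carboxyl, and the new centre need not be controlled because it becomes trigonal in step 11.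

Step 11
Reactants: 20 TMSE (6S)-2-oxo-6-[(5R,6S)-6-SC-5,6-dimethylcyclohex-1-en-1-yl]oxane-3-carboxylate
Product: 23 (1S,5S,6R,8aS)-5-SC-5,6-dimethyl-1-[(TMSE-oxy)carbonyl]-1,2,3,5,6,7,8,8a-octahydronaphthalene-1-carboxylic acid, via silyl ketene acetal 21 (not isolated), via silyl ester 22 (not isolated)
Conditions: t-BuMe2SiOTf, Et3N, CH2Cl2, 0 °C; then xylene, 150 °C (sealed, degassed); then AcOH/THF/H2O, rt
Reagents that add atoms: none
Why: O-silylation of the malonate-type lactone gives ketene acetal 21, whose array C4=C(OSi)–O–C1–C10=C5 is an allyl vinyl ether, and on heating a [3,3] Ireland–Claisen rearrangement forms C4–C5 while C1–O breaks, so the six-membered lactone contracts to carbocyclic ring A with the C1=C10 alkene and the quaternary C4 in one event. The closest known reaction type is the Ireland–Claisen ring contraction of 6-alkenyl δ-lactone silyl ketene acetals to cyclohex-3-enecarboxylic acids. Ring A closes as a six-membered ring through a boat-shaped, bicyclo[2.2.2]octane-like transition state, the only geometry the two-atom C2–C3 bridge allows, which is also why the ring alkene is cis. C5 is set by suprafacial chirality transfer from the (S)-carbinol C1 (the new bond enters the ring-B face that carried the C1–O bond, anti to the C9 side chain), and C4 by the ring-fixed ketene acetal geometry in the boat, which places the lactone carbon cis to C6 and the added ester cis to the C5 hydrogen. The only selectivity needed is this diastereoselectivity, secured by the lactone ring and by the reagent-controlled reduction of step 9. Because the α-ester makes the ketene acetal less electron-rich than in a simple lactone a higher temperature is planned, and the bulky silyl ester should not lose CO2 before the mild hydrolysis.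

Step 12
Reactants: 23 (1S,5S,6R,8aS)-5-SC-5,6-dimethyl-1-[(TMSE-oxy)carbonyl]-1,2,3,5,6,7,8,8a-octahydronaphthalene-1-carboxylic acid
Product: 25 TMSE (1S,5S,6R,8aS)-1-formyl-5-SC-5,6-dimethyl-1,2,3,5,6,7,8,8a-octahydronaphthalene-1-carboxylate, via acid chloride 24 (not isolated)
Conditions: 1-chloro-N,N,2-trimethylprop-1-en-1-amine, CH2Cl2, 0 °C to rt; then LiAlH(Ot-Bu)3, THF, −78 °C
Reagents that add atoms: none
Why: The acid chloride is formed under neutral conditions and its partial reduction by the hindered alkoxyaluminium hydride at low temperature should stop at the aldehyde without touching the neopentyl-type ester.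

Step 13
Reactants: 25 TMSE (1S,5S,6R,8aS)-1-formyl-5-SC-5,6-dimethyl-1,2,3,5,6,7,8,8a-octahydronaphthalene-1-carboxylate
Product: 27 TMSE (1S,5S,6R,8aS)-5-SC-1,5,6-trimethyl-1,2,3,5,6,7,8,8a-octahydronaphthalene-1-carboxylate, via tosylhydrazone 26 (not isolated)
Conditions: TsNHNH2, 4 Å molecular sieves, CHCl3, rt; then catecholborane, 0 °C to rt; then NaOAc·3H2O, 60 °C
Reagents that add atoms: none
Why: Hydride reduction of the tosylhydrazone followed by loss of sulfinate and N2 from the diazene (the mild counterpart of the Wolff–Kishner reduction) should turn the formyl group into the C4 methyl, and no alkene migration is expected because the aldehyde is not conjugated.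

Step 14
Reactants: 27 TMSE (1S,5S,6R,8aS)-5-SC-1,5,6-trimethyl-1,2,3,5,6,7,8,8a-octahydronaphthalene-1-carboxylate
Product: 28 (1S,5S,6R,8aS)-5-[(E)-5-hydroxy-3-methylpent-3-en-1-yl]-1,5,6-trimethyl-1,2,3,5,6,7,8,8a-octahydronaphthalene-1-carboxylic acid
Conditions: Bu4NF, THF, rt; aqueous NH4Cl work-up
Reagents that add atoms: none
Why: Fluoride cleaves the silyl ether and, by attack at silicon and β-elimination remote from the hindered carbonyl, also frees the tertiary acid in the same operation.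

Step 15
Reactants: 28 (1S,5S,6R,8aS)-5-[(E)-5-hydroxy-3-methylpent-3-en-1-yl]-1,5,6-trimethyl-1,2,3,5,6,7,8,8a-octahydronaphthalene-1-carboxylic acid
Product: 29 (1S,5S,6R,8aS)-1,5,6-trimethyl-5-[(E)-3-methyl-5-(propanoyloxy)pent-3-en-1-yl]-1,2,3,5,6,7,8,8a-octahydronaphthalene-1-carboxylic acid
Conditions: (EtCO)2O, Et3N, DMAP (cat.), CH2Cl2, 0 °C; then aqueous NaHCO3; work-up at pH 4
Reagents that add atoms: propanoic anhydride CCC(=O)OC(=O)CC
Why: DMAP-catalysed acylation should take place at the primary allylic alcohol, and any mixed anhydride formed at the hindered tertiary acid should be hydrolysed back during the bicarbonate treatment.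

**Compound list**

1 | 2-methylcyclohex-2-en-1-one | CC1=CCCCC1=O | starting material
2 | dimethylaluminium (3R)-2,3-dimethylcyclohex-1-en-1-olate | CC1=C(O[Al](C)C)CCC[C@H]1C | intermediate
3 | (R)-[(2,3-dimethylcyclohex-1-en-1-yl)oxy]trimethylsilane | CC1=C(O[Si](C)(C)C)CCC[C@H]1C | intermediate
4 | lithium (3R)-2,3-dimethylcyclohex-1-en-1-olate | CC1=C(O[Li])CCC[C@H]1C | intermediate
5 | (2S,3R)-2,3-dimethyl-2-[2-(phenylsulfinyl)ethyl]cyclohexan-1-one (both sulfur epimers) | O=S(CC[C@]1(C)C(=O)CCC[C@H]1C)c2ccccc2 | intermediate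
6 | (2S,3R)-2-ethenyl-2,3-dimethylcyclohexan-1-one | C=C[C@]1(C)C(=O)CCC[C@H]1C | intermediate
7 | but-2-yn-1-ol | CC#CCO | starting material
8 | (but-2-yn-1-yloxy)(tert-butyl)diphenylsilane | CC#CCO[Si](c1ccccc1)(c1ccccc1)C(C)(C)C | intermediate
9 | chlorobis(cyclopentadienyl)[(E)-4-(tert-butyldiphenylsilyloxy)but-2-en-2-yl]zirconium | C/C(=C\CO[Si](c1ccccc1)(c1ccccc1)C(C)(C)C)[Zr](Cl)(C1C=CC=C1)C1C=CC=C1 | intermediate
10 | (E)-tert-butyl[(3-iodobut-2-en-1-yl)oxy]diphenylsilane | C/C(I)=C\CO[Si](c1ccccc1)(c1ccccc1)C(C)(C)C | intermediate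
11 | (2S,3R)-2-[2-(9-borabicyclo[3.3.1]nonan-9-yl)ethyl]-2,3-dimethylcyclohexan-1-one | C1CCC2CCCC1B2CC[C@]3(C)C(=O)CCC[C@H]3C | intermediate
12 | (2S,3R)-2-[(E)-5-(tert-butyldiphenylsilyloxy)-3-methylpent-3-en-1-yl]-2,3-dimethylcyclohexan-1-one | CC(C)(C)[Si](c2ccccc2)(c3ccccc3)OC/C=C(\C)CC[C@]1(C)C(=O)CCC[C@H]1C | intermediate
13 | potassium (5R,6S)-6-[(E)-5-(tert-butyldiphenylsilyloxy)-3-methylpent-3-en-1-yl]-5,6-dimethylcyclohex-1-en-1-olate | CC(C)(C)[Si](c2ccccc2)(c3ccccc3)OC/C=C(\C)CC[C@]1(C)C(O[K])=CCC[C@H]1C | intermediate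
14 | (5R,6S)-6-[(E)-5-(tert-butyldiphenylsilyloxy)-3-methylpent-3-en-1-yl]-5,6-dimethylcyclohex-1-en-1-yl trifluoromethanesulfonate | CC(C)(C)[Si](c2ccccc2)(c3ccccc3)OC/C=C(\C)CC[C@]1(C)C(OS(=O)(=O)C(F)(F)F)=CCC[C@H]1C | intermediate
15 | (4-ethoxy-4-oxobutyl)zinc bromide | CCOC(=O)CCC[Zn]Br | starting material
16 | ethyl 5-{(5R,6S)-6-[(E)-5-(tert-butyldiphenylsilyloxy)-3-methylpent-3-en-1-yl]-5,6-dimethylcyclohex-1-en-1-yl}-5-oxopentanoate | CC(C)(C)[Si](c2ccccc2)(c3ccccc3)OC/C=C(\C)CC[C@]1(C)C(C(=O)CCCC(=O)OCC)=CCC[C@H]1C | intermediate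
17 | ethyl (5S)-5-{(5R,6S)-6-[(E)-5-(tert-butyldiphenylsilyloxy)-3-methylpent-3-en-1-yl]-5,6-dimethylcyclohex-1-en-1-yl}-5-hydroxypentanoate | CC(C)(C)[Si](c2ccccc2)(c3ccccc3)OC/C=C(\C)CC[C@]1(C)C([C@@H](O)CCCC(=O)OCC)=CCC[C@H]1C | intermediate
18 | (6S)-6-{(5R,6S)-6-[(E)-5-(tert-butyldiphenylsilyloxy)-3-methylpent-3-en-1-yl]-5,6-dimethylcyclohex-1-en-1-yl}oxan-2-one | CC(C)(C)[Si](c2ccccc2)(c3ccccc3)OC/C=C(\C)CC[C@]1(C)C([C@@H]4CCCC(=O)O4)=CCC[C@H]1C | intermediate
19 | lithium (2S)-2-{(5R,6S)-6-[(E)-5-(tert-butyldiphenylsilyloxy)-3-methylpent-3-en-1-yl]-5,6-dimethylcyclohex-1-en-1-yl}-3,4-dihydro-2H-pyran-6-olate | CC(C)(C)[Si](c2ccccc2)(c3ccccc3)OC/C=C(\C)CC[C@]1(C)C([C@@H]4CCC=C(O[Li])O4)=CCC[C@H]1C | intermediate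
20 | 2-(trimethylsilyl)ethyl (6S)-6-{(5R,6S)-6-[(E)-5-(tert-butyldiphenylsilyloxy)-3-methylpent-3-en-1-yl]-5,6-dimethylcyclohex-1-en-1-yl}-2-oxooxane-3-carboxylate (C3 epimers) | CC(C)(C)[Si](c2ccccc2)(c3ccccc3)OC/C=C(\C)CC[C@]1(C)C([C@@H]4CCC(C(=O)OCC[Si](C)(C)C)C(=O)O4)=CCC[C@H]1C | intermediate
21 | 2-(trimethylsilyl)ethyl (2S)-6-(tert-butyldimethylsilyloxy)-2-{(5R,6S)-6-[(E)-5-(tert-butyldiphenylsilyloxy)-3-methylpent-3-en-1-yl]-5,6-dimethylcyclohex-1-en-1-yl}-3,4-dihydro-2H-pyran-5-carboxylate | CC(C)(C)[Si](c2ccccc2)(c3ccccc3)OC/C=C(\C)CC[C@]1(C)C([C@@H]4CCC(C(=O)OCC[Si](C)(C)C)=C(O[Si](C)(C)C(C)(C)C)O4)=CCC[C@H]1C | intermediate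
22 | 1-(tert-butyldimethylsilyl) 1-[2-(trimethylsilyl)ethyl] (1R,5S,6R,8aS)-5-[(E)-5-(tert-butyldiphenylsilyloxy)-3-methylpent-3-en-1-yl]-5,6-dimethyl-1,2,3,5,6,7,8,8a-octahydronaphthalene-1,1-dicarboxylate | CC(C)(C)[Si](c2ccccc2)(c3ccccc3)OC/C=C(\C)CC[C@]1(C)C4=CCC[C@](C(=O)O[Si](C)(C)C(C)(C)C)(C(=O)OCC[Si](C)(C)C)[C@H]4CC[C@H]1C | intermediate
23 | (1S,5S,6R,8aS)-5-[(E)-5-(tert-butyldiphenylsilyloxy)-3-methylpent-3-en-1-yl]-5,6-dimethyl-1-{[2-(trimethylsilyl)ethoxy]carbonyl}-1,2,3,5,6,7,8,8a-octahydronaphthalene-1-carboxylic acid | CC(C)(C)[Si](c2ccccc2)(c3ccccc3)OC/C=C(\C)CC[C@]1(C)C4=CCC[C@](C(=O)O)(C(=O)OCC[Si](C)(C)C)[C@H]4CC[C@H]1C | intermediate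
24 | 2-(trimethylsilyl)ethyl (1R,5S,6R,8aS)-5-[(E)-5-(tert-butyldiphenylsilyloxy)-3-methylpent-3-en-1-yl]-1-(chlorocarbonyl)-5,6-dimethyl-1,2,3,5,6,7,8,8a-octahydronaphthalene-1-carboxylate | CC(C)(C)[Si](c2ccccc2)(c3ccccc3)OC/C=C(\C)CC[C@]1(C)C4=CCC[C@](C(Cl)=O)(C(=O)OCC[Si](C)(C)C)[C@H]4CC[C@H]1C | intermediate
25 | 2-(trimethylsilyl)ethyl (1S,5S,6R,8aS)-5-[(E)-5-(tert-butyldiphenylsilyloxy)-3-methylpent-3-en-1-yl]-1-formyl-5,6-dimethyl-1,2,3,5,6,7,8,8a-octahydronaphthalene-1-carboxylate | CC(C)(C)[Si](c2ccccc2)(c3ccccc3)OC/C=C(\C)CC[C@]1(C)C4=CCC[C@](C=O)(C(=O)OCC[Si](C)(C)C)[C@H]4CC[C@H]1C | intermediate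
26 | 4-methylbenzenesulfonylhydrazone of 25 | CC(C)(C)[Si](c2ccccc2)(c3ccccc3)OC/C=C(\C)CC[C@]1(C)C4=CCC[C@](C=NNS(=O)(=O)c5ccc(C)cc5)(C(=O)OCC[Si](C)(C)C)[C@H]4CC[C@H]1C | intermediate
27 | 2-(trimethylsilyl)ethyl (1S,5S,6R,8aS)-5-[(E)-5-(tert-butyldiphenylsilyloxy)-3-methylpent-3-en-1-yl]-1,5,6-trimethyl-1,2,3,5,6,7,8,8a-octahydronaphthalene-1-carboxylate | CC(C)(C)[Si](c2ccccc2)(c3ccccc3)OC/C=C(\C)CC[C@]1(C)C4=CCC[C@](C)(C(=O)OCC[Si](C)(C)C)[C@H]4CC[C@H]1C | intermediate
28 | (1S,5S,6R,8aS)-5-[(E)-5-hydroxy-3-methylpent-3-en-1-yl]-1,5,6-trimethyl-1,2,3,5,6,7,8,8a-octahydronaphthalene-1-carboxylic acid | OC/C=C(\C)CC[C@]1(C)C2=CCC[C@](C)(C(=O)O)[C@H]2CC[C@H]1C | intermediate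
29 | (1S,5S,6R,8aS)-1,5,6-trimethyl-5-[(E)-3-methyl-5-(propanoyloxy)pent-3-en-1-yl]-1,2,3,5,6,7,8,8a-octahydronaphthalene-1-carboxylic acid | CCC(=O)OC/C=C(\C)CC[C@]1(C)C2=CCC[C@](C)(C(=O)O)[C@H]2CC[C@H]1C | target

**Step count**

Total steps: 15. Longest linear sequence: 13 steps (steps 1–3 and 6–15, from 1 to 29); steps 4 and 5 make the side-chain iodide 10.

**Steps most likely to fail**

Step 11. The α-ester makes the ketene acetal electron-poor, so the rearrangement may be slow and may need a temperature at which the malonate-type silyl ester loses CO2 or the allylic C1–O bond ionises. The fallback sets out from 18 and comes back at 23; it separates ring closure from construction of the quaternary centre. Lactone 18 is enolised with LiN(i-Pr)2 and silylated (t-BuMe2SiCl, THF/HMPA, −78 °C) to the unsubstituted, electron-rich silyl ketene acetal F1. This should contract in toluene at about 105 °C through the same boat to silyl ester F2, and aqueous acetic acid then gives acid F3. In F3, C5 is already correct and the carboxyl (the future methyl carbon) is trans to the C5 hydrogen. LiN(i-Pr)2 (2.2 equiv) then gives dilithium enediolate F4, and C-acylation with 4-nitrophenyl 2-(trimethylsilyl)ethyl carbonate from the equatorial direction (cis to the axial C5 hydrogen) should give 23. In this variant the C4 configuration rests on the facial selectivity of the enediolate and not on the pericyclic geometry, so a minor C4 epimer may have to be removed at 23.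

Step 8. Oxidative addition at the enol triflate flanked by the quaternary C9 may be slow, and direct alkyl transfer may compete with CO insertion. The fallback sets out from 14 and comes back at 18. Nozaki–Hiyama–Kishi coupling of 14 with commercial methyl 5-oxopentanoate (CrCl2, NiCl2 (cat.), DMF/THF) gives allylic alcohol F5 as a mixture of C1 epimers, and Dess–Martin oxidation converges both to keto ester F6. Corey–Bakshi–Shibata reduction as in step 9 then gives hydroxy ester F7, and PPTS-catalysed lactonisation returns 18.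

Step 6. Reduction of the ketone by 9-BBN may compete with hydroboration of the neopentyl-type vinyl group. The fallback sets out from 6 and comes back at 14, removing the carbonyl before the borane is introduced. Ketone 6 is deprotonated (KN(SiMe3)2, THF, −78 °C) to potassium enolate F8 and triflated with PhNTf2 to dienyl triflate F9. 9-BBN should then add only to the terminal vinyl group to give alkylborane F10, and coupling with 10 at room temperature (PdCl2(dppf), AsPh3, Cs2CO3), where the vinyl iodide should react in preference to the hindered enol triflate, gives 14 directly.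

**Further compounds**

F1 | step 11 | tert-butyldimethylsilyl ketene acetal of 18 (6-silyloxy-3,4-dihydro-2H-pyran, 2S) | CC(C)(C)[Si](c2ccccc2)(c3ccccc3)OC/C=C(\C)CC[C@]1(C)C([C@@H]4CCC=C(O[Si](C)(C)C(C)(C)C)O4)=CCC[C@H]1C
F2 | step 11 | tert-butyldimethylsilyl (1R,5S,6R,8aR)-5-[(E)-5-(tert-butyldiphenylsilyloxy)-3-methylpent-3-en-1-yl]-5,6-dimethyl-1,2,3,5,6,7,8,8a-octahydronaphthalene-1-carboxylate | CC(C)(C)[Si](c2ccccc2)(c3ccccc3)OC/C=C(\C)CC[C@]1(C)C4=CCC[C@@H](C(=O)O[Si](C)(C)C(C)(C)C)[C@H]4CC[C@H]1C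
F3 | step 11 | (1R,5S,6R,8aR)-5-[(E)-5-(tert-butyldiphenylsilyloxy)-3-methylpent-3-en-1-yl]-5,6-dimethyl-1,2,3,5,6,7,8,8a-octahydronaphthalene-1-carboxylic acid | CC(C)(C)[Si](c2ccccc2)(c3ccccc3)OC/C=C(\C)CC[C@]1(C)C4=CCC[C@@H](C(=O)O)[C@H]4CC[C@H]1C
F4 | step 11 | dilithium enediolate of F3 | CC(C)(C)[Si](c2ccccc2)(c3ccccc3)OC/C=C(\C)CC[C@]1(C)C4=CCCC(=C(O[Li])O[Li])[C@H]4CC[C@H]1C
F5 | step 8 | methyl 5-{(5R,6S)-6-[(E)-5-(tert-butyldiphenylsilyloxy)-3-methylpent-3-en-1-yl]-5,6-dimethylcyclohex-1-en-1-yl}-5-hydroxypentanoate (C5 epimers) | CC(C)(C)[Si](c2ccccc2)(c3ccccc3)OC/C=C(\C)CC[C@]1(C)C(C(O)CCCC(=O)OC)=CCC[C@H]1C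
F6 | step 8 | methyl 5-{(5R,6S)-6-[(E)-5-(tert-butyldiphenylsilyloxy)-3-methylpent-3-en-1-yl]-5,6-dimethylcyclohex-1-en-1-yl}-5-oxopentanoate | CC(C)(C)[Si](c2ccccc2)(c3ccccc3)OC/C=C(\C)CC[C@]1(C)C(C(=O)CCCC(=O)OC)=CCC[C@H]1C
F7 | step 8 | methyl (5S)-5-{(5R,6S)-6-[(E)-5-(tert-butyldiphenylsilyloxy)-3-methylpent-3-en-1-yl]-5,6-dimethylcyclohex-1-en-1-yl}-5-hydroxypentanoate | CC(C)(C)[Si](c2ccccc2)(c3ccccc3)OC/C=C(\C)CC[C@]1(C)C([C@@H](O)CCCC(=O)OC)=CCC[C@H]1C
F8 | step 6 | potassium (5R,6S)-6-ethenyl-5,6-dimethylcyclohex-1-en-1-olate | C=C[C@]1(C)C(O[K])=CCC[C@H]1C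
F9 | step 6 | (5R,6S)-6-ethenyl-5,6-dimethylcyclohex-1-en-1-yl trifluoromethanesulfonate | C=C[C@]1(C)C(OS(=O)(=O)C(F)(F)F)=CCC[C@H]1C
F10 | step 6 | (5R,6S)-6-[2-(9-borabicyclo[3.3.1]nonan-9-yl)ethyl]-5,6-dimethylcyclohex-1-en-1-yl trifluoromethanesulfonate | C1CCC2CCCC1B2CC[C@]3(C)C(OS(=O)(=O)C(F)(F)F)=CCC[C@H]3C
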